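The data were computed for substances that don't exist; scatter was added.

The epsilon run, with half the X of the theta run, made Z at 32.5 mM min⁻¹ over its first 1.3 min against 36.8 mM min⁻¹ for theta, a ratio of 0.883. Between 3.7 min and 6.3 min it made 3.31 mM min⁻¹ against 9.08 mM min⁻¹, a ratio of 0.365. A catalyst decaying on a clock keeps such a ratio fixed at equal L, so the clock reading looks doubtful. The eta run, with twice the L, opened at 61.1 mM min⁻¹, faster than theta, yet late on it made 6.12 mM min⁻¹, less than theta. Meanwhile the theta reading at 6.3 min, 43.8% of the X, stands well below the 80.0% that E, the limiting reagent, allows. So X seems to leave by a second road.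

| flask | X | E | L | time |
|---|---|---|---|---|
| theta | 300 mM | 240 mM | 30.0 mM |  |
| eta | 300 mM | 240 mM | 60.0 mM |  |
| zeta | 300 mM | 480 mM | 30.0 mM |  |
| epsilon | 150 mM | 240 mM | 30.0 mM |  |
| delta | 300 mM | 240 mM | 30.0 mM | 13 min |

- theta run (time / min: [Z] / mM): 0.25: 10.3; 0.43: 17.0; 0.74: 28.4; 1.3: 47.8; 2.2: 73.7; 3.7: 107.9; 6.3: 131.5
- eta run (time / min: [Z] / mM): 0.25: 17.0; 0.43: 28.2; 0.74: 48.4; 1.3: 79.4; 2.2: 120.1; 3.7: 162.6; 6.3: 178.5
- zeta run (time / min: [Z] / mM): 0.25: 13.6; 0.43: 21.9; 0.74: 37.4; 1.3: 59.9; 2.2: 97.3; 3.7: 138.4; 6.3: 154.2
- epsilon run (time / min: [Z] / mM): 0.25: 6.0; 0.43: 14.7; 0.74: 24.1; 1.3: 42.3; 2.2: 64.3; 3.7: 84.0; 6.3: 92.6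

(scatter of a reading: 0.9 mM)

- how the opening rate goes with [E] round the charge of the theta run: the exponent of the rate at two percent of X gone to Z
- how the opening rate goes with [L] round the charge of the theta run: the exponent of the rate at two percent of X gone to Z
- Z in the delta run at 13 min, as a share of the X charged

- Overall: X + E -> Z, with L as catalyst.
- Constant volume, constant temperature.
- A reading of a species includes what of it is bound.
- "The second partner" is E.
- An order is taken over about fifteen percent of the charge, up and down.

Treat each flask as a race. Z forms at a steady rate r, the opening one, while a first-order drain removes X. Replace the falling X by its mean, half the charge. The share of X reaching Z, the selectivity, is then r divided by r plus the drain on that mean. Read backwards, with the last reading as the share, each run gives a constant: 0.277 min⁻¹ for eta, 0.290 min⁻¹ for zeta and 0.269 min⁻¹ for epsilon. Doubled L, doubled E and halved X hardly move it, as a drain proportional to X requires. Their mean, 0.279 min⁻¹, is the drain constant, the fraction of the mean X lost per minute in this race. Set against theta's rate and charge, it gives a share of 46.8%.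

The objection is the mean itself. X sags below a straight fall, so the chord overstates the drain. For steady r and a true exponential drain the share is ln(1+B)/B, where B is the drain on the full charge over r. At theta's B of 2.28 the chord's error is 5.4 percentage points. But the constant was read through the same chord, at a mean B of 1.50, where the error is 3.9 points. The difference left is 1.5 points. A second objection pulls the other way: r sags too as X falls, and that is not reckoned here. The share of 46.8% stands, with a margin of a point or two.

The forecast gave 0.44 for the order in E, 0.78 for the order in L and 47.5% at 13 min, with the words “Catalyst death is the likely cause”.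

The delta run gives 45.1% at 13 min, with orders of 0.44 in E and 0.75 in L.

    L + X ⇌ LX, settled at all times (59.30 L mol⁻¹)
    LX + E ⇌ LXE, settled at all times (15.90 L mol⁻¹)
    LXE → Z + L (1.398 min⁻¹)
    X → Vy (0.4464 min⁻¹)
    X + E → Z (0.1512 L mol⁻¹ min⁻¹)

Put back through the rule with theta's opening rate, since the charges match, the delta share gives a drain constant of 0.299 min⁻¹, above the neighbours' 0.279 min⁻¹, so the reckoned share stood 1.7 points high. The turning of X into Vy is what holds the share down: the delta run without that step reaches 77.8% against 45.1%. At 13 min that second flask stands just under the 80.0% that E allows.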